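The route rests on an intramolecular Diels–Alder reaction of a vinylallene (eudesmane numbering throughout). The diene C5=C6–C7=C8, whose terminus C5 is the central allene carbon, adds the tethered isopropenyl alkene C9=C10. This closes rings A and B at once, forms C5–C10 and C8–C9, and sets the quaternary centre C10 from the allene axis. The step exploits the fact that C5, the hydroperoxide-bearing ring-fusion carbon, sits next to the C4 exocyclic methylene: the distal allene bond emerges as a C4=C5 alkene, which a final singlet-oxygen ene reaction converts into that array. The precursor is an acyclic (5S)-allenol made by Sharpless epoxidation and anti-SN2′ cuprate opening.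

Key step: step 5

Remark: C1–C15 are the eudesmane positions of the target (C3 ester carbinol, C5 hydroperoxide carbon, C7 acrylate-bearing carbon, C10 methyl-bearing quaternary carbon) and are used for all intermediates; (aR) denotes the axial configuration of the allene.

Step 1
Reactants: 1 (2Z)-3-methylpent-2-en-4-yn-1-ol
Product: 2 [(2S,3R)-3-ethynyl-3-methyloxiran-2-yl]methanol
Conditions: Ti(OiPr)4 (10 mol%), L-(+)-diethyl tartrate (12 mol%), t-BuOOH, 4 Å MS, CH2Cl2, −20 °C
Reagents that add atoms: tert-butyl hydroperoxide, CC(C)(C)OO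
Why: Sharpless asymmetric epoxidation of a primary allylic alcohol, in which the titanium L-(+)-tartrate complex should deliver oxygen to the enantioface that gives the 2S epoxy alcohol (the sense known for nerol-type Z-3,3-disubstituted substrates), the Z geometry being carried into the cis (2S,3R) oxirane that fixes C3 and C4 while the alkyne stays inert.

Step 2
Reactants: 2 [(2S,3R)-3-ethynyl-3-methyloxiran-2-yl]methanol; 3 2-bromo-3,3-diethoxyprop-1-ene
Product: 6 (2R,aR)-6-(diethoxymethyl)-3-methylhepta-3,4,6-triene-1,2-diol, via alkenyllithium 4 (not isolated), via lithium dialkenylcuprate 5 (not isolated)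
Conditions: 3, t-BuLi (2 equiv), Et2O, −78 °C; CuI (0.5 equiv per Li); then 2 (0.45 equiv per Cu), −78 → −40 °C; aq. NH4Cl
Reagents that add atoms: none
Why: Anti-selective SN2′ (1,3-) substitution of an alkynyl oxirane by a lithium dialkenylcuprate, in which copper attacks the alkyne terminus C6 anti to the breaking C4–O bond so that the configuration of epoxide carbon C4 is transferred into the (aR) allene axis, while C3 keeps its configuration because its C–O bond is not broken (its descriptor changes to R only through priority).

Step 3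
Reactants: 6 (2R,aR)-6-(diethoxymethyl)-3-methylhepta-3,4,6-triene-1,2-diol
Product: 7 (2R,aR)-6-(diethoxymethyl)-2-hydroxy-3-methylhepta-3,4,6-trien-1-yl 4-methylbenzenesulfonate
Conditions: TsCl, Et3N, Bu2SnO (cat.), CH2Cl2, 0 °C
Reagents that add atoms: p-toluenesulfonyl chloride, Cc1ccc(cc1)S(=O)(=O)Cl
Why: Dibutyltin oxide-catalysed regioselective monosulfonylation of a 1,2-diol through its stannylene acetal should activate only the primary hydroxyl and touches no stereocentre.

Step 4
Reactants: 7 (2R,aR)-6-(diethoxymethyl)-2-hydroxy-3-methylhepta-3,4,6-trien-1-yl 4-methylbenzenesulfonate; 8 (2-methylprop-2-en-1-yl)magnesium chloride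
Product: 10 (5S,aR)-9-(diethoxymethyl)-2,6-dimethyldeca-1,6,7,9-tetraen-5-ol, via allenyl oxirane 9 (not isolated)
Conditions: CH2=C(CH3)CH2MgCl (3 equiv), THF, −20 °C → rt; aq. NH4Cl
Reagents that add atoms: none
Why: The first equivalent of Grignard reagent forms the magnesium alkoxide, which closes to the terminal epoxide by intramolecular Williamson displacement without touching the C3–O bond, and the allylic Grignard reagent then opens the oxirane by SN2 attack at the unhindered CH2 (direct displacement of the tosylate converges on the same product), forming C1–C2 without copper so that SN2′ attack on the allenyl oxirane is avoided.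

Step 5
Reactants: 10 (5S,aR)-9-(diethoxymethyl)-2,6-dimethyldeca-1,6,7,9-tetraen-5-ol
Product: 11 (2S,4aS)-7-(diethoxymethyl)-1,4a-dimethyl-2,3,4,4a,5,6-hexahydronaphthalen-2-ol
Conditions: PhMe (0.01 M), BHT (cat.), 140 °C, sealed tube, Ar
Reagents that add atoms: none
Why: On heating, the vinylallene should undergo a concerted suprafacial [4+2] cycloaddition in which the s-cis diene C5=C6–C7=C8 (C5 is the central allene carbon) is the 4π partner and the tethered, unactivated isopropenyl alkene C9=C10 the 2π partner; the closest known reaction type is the type 1 intramolecular Diels–Alder reaction of vinylallenes, which are more reactive dienes than simple 1,3-dienes because the diene terminus is unhindered and allene strain is released. Ring B is closed by the cycloaddition itself (bonds C5–C10 and C8–C9, new C6=C7), and ring A is closed in the fused mode through the four-atom tether C4–C3–C2–C1, the distal allene bond surviving as the tetrasubstituted C4=C5 alkene inside ring A. The single new stereocentre, C10, is controlled by the allene axis: C3 stands out of the diene plane on C4, so the alkene can bond to C5 only from that face, and because C9 must reach C8 while C1 stays in the plane of the forming ring A, the C10 methyl is forced to the side away from the diene, which for the (aR) axis gives 10S, cis to the 3-hydroxyl (axis-to-centre chirality transfer). The step needs periselectivity ([4+2] rather than allene [2+2], ene or dimerisation) and the fused regiochemistry; these are secured by the tether length (a six-membered ring A is possible only for the C5–C10/C8–C9 pairing), the 2-substituent on the diene that favours the s-cis conformer, high dilution and the lack of a hydrogen placed for a [1,5]-shift. No endo/exo question arises because C5 becomes trigonal.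

Step 6
Reactants: 11 (2S,4aS)-7-(diethoxymethyl)-1,4a-dimethyl-2,3,4,4a,5,6-hexahydronaphthalen-2-ol
Product: 12 (2S,4aS,7R)-7-(diethoxymethyl)-1,4a-dimethyl-2,3,4,4a,5,6,7,8-octahydronaphthalen-2-ol
Conditions: 2-O2NC6H4SO2NHNH2 (excess, in portions), Et3N, CH2Cl2, rt
Reagents that add atoms: none
Why: Diimide generated in situ transfers two hydrogens in a concerted syn 1,2-fashion to the less substituted conjugated C6=C7 bond and should leave the hindered tetrasubstituted C4=C5 bond, and approach anti to the axial C10 methyl (α-face, as in additions to steroidal 4,6-dienes) should place the new C7–H trans to that methyl, giving 7R.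

Step 7
Reactants: 12 (2S,4aS,7R)-7-(diethoxymethyl)-1,4a-dimethyl-2,3,4,4a,5,6,7,8-octahydronaphthalen-2-ol
Product: 13 (2R,4aS,7S)-7-hydroxy-4a,8-dimethyl-1,2,3,4,4a,5,6,7-octahydronaphthalene-2-carbaldehyde
Conditions: PPTS, acetone/H2O (10:1), 40 °C
Reagents that add atoms: water, O
Why: Acid-catalysed acetal hydrolysis under buffered pyridinium conditions should unmask the aldehyde without ionising the allylic alcohol, and C7 already carries the equatorial substituent so no stereocentre changes.

Step 8
Reactants: 13 (2R,4aS,7S)-7-hydroxy-4a,8-dimethyl-1,2,3,4,4a,5,6,7-octahydronaphthalene-2-carbaldehyde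
Product: 14 (2S,4aS,7R)-7-ethynyl-1,4a-dimethyl-2,3,4,4a,5,6,7,8-octahydronaphthalen-2-ol
Conditions: dimethyl (1-diazo-2-oxopropyl)phosphonate, K2CO3, MeOH, 0 °C → rt
Reagents that add atoms: dimethyl (1-diazo-2-oxopropyl)phosphonate, COP(=O)(OC)C(=[N+]=[N-])C(C)=O
Why: Ohira–Bestmann (Seyferth–Gilbert) homologation converts the aldehyde into the terminal alkyne through a diazoalkene and alkylidene carbene 1,2-shift under mild carbonate conditions, so C7 should keep its configuration (the equatorial epimer is also the thermodynamically preferred one).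

Step 9
Reactants: 14 (2S,4aS,7R)-7-ethynyl-1,4a-dimethyl-2,3,4,4a,5,6,7,8-octahydronaphthalen-2-ol
Product: 15 methyl 2-[(2R,4aS,7S)-7-hydroxy-4a,8-dimethyl-1,2,3,4,4a,5,6,7-octahydronaphthalen-2-yl]prop-2-enoate
Conditions: Pd(OAc)2 (cat.), 2-(diphenylphosphino)pyridine, MsOH (cat.), CO (20 bar), MeOH, 50 °C
Reagents that add atoms: carbon monoxide, [C-]#[O+]; methanol, CO
Why: Palladium hydride/2-pyridylphosphine-catalysed Markovnikov hydromethoxycarbonylation of a terminal alkyne places the ester on the internal carbon and should give the 2-substituted acrylate (C11=C13, C12 ester) directly without affecting any stereocentre.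

Step 10
Reactants: 15 methyl 2-[(2R,4aS,7S)-7-hydroxy-4a,8-dimethyl-1,2,3,4,4a,5,6,7-octahydronaphthalen-2-yl]prop-2-enoate; 16 (2Z)-2-methylbut-2-enoic acid (angelic acid)
Product: 18 (2S,4aS,7R)-7-(3-methoxy-3-oxoprop-1-en-2-yl)-1,4a-dimethyl-2,3,4,4a,5,6,7,8-octahydronaphthalen-2-yl (2Z)-2-methylbut-2-enoate, via mixed anhydride 17 (not isolated)
Conditions: 16, 2,4,6-Cl3C6H2COCl, Et3N, PhMe, rt; then 15, 75 °C (no DMAP)
Reagents that add atoms: none
Why: Yamaguchi-type mixed-anhydride esterification run without DMAP acylates the equatorial allylic alcohol with retention at C3 and is the established way to avoid Z to E isomerisation of the angelate.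

Step 11
Reactants: 18 (2S,4aS,7R)-7-(3-methoxy-3-oxoprop-1-en-2-yl)-1,4a-dimethyl-2,3,4,4a,5,6,7,8-octahydronaphthalen-2-yl (2Z)-2-methylbut-2-enoate
Product: 19 methyl 2-[(2R,4aS,7S,8aS)-8a-hydroperoxy-4a-methyl-8-methylidene-7-{[(2Z)-2-methylbut-2-enoyl]oxy}decahydronaphthalen-2-yl]prop-2-enoate (target)
Conditions: O2, visible light, tetraphenylporphyrin (cat.), CH2Cl2, −20 °C; non-reductive work-up
Reagents that add atoms: dioxygen, O=O
Why: Schenck ene reaction of singlet oxygen with the only electron-rich alkene (tetrasubstituted C4=C5), in which oxygen should add to C5 from the α-face, anti to the axial C10 methyl and the 3β-acyloxy group, and abstract hydrogen from the C15 methyl geminal to the oxygenated allylic carbon C3 (geminal directing effect, H3 being deactivated), giving the 5α-hydroperoxide (5S) with the C4 exocyclic methylene.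

Compound list
1 | (2Z)-3-methylpent-2-en-4-yn-1-ol | C#C/C(C)=C\CO | starting material
2 | [(2S,3R)-3-ethynyl-3-methyloxiran-2-yl]methanol | OC[C@@H]1O[C@]1(C)C#C | intermediate
3 | 2-bromo-3,3-diethoxyprop-1-ene | C=C(Br)C(OCC)OCC | starting material
4 | (3,3-diethoxyprop-1-en-2-yl)lithium | [Li]C(=C)C(OCC)OCC | intermediate (not isolated)
5 | lithium bis(3,3-diethoxyprop-1-en-2-yl)cuprate LiCu[C(=CH2)CH(OEt)2]2 | [Li+].C=C([Cu-]C(=C)C(OCC)OCC)C(OCC)OCC | intermediate (not isolated)
6 | (2R,aR)-6-(diethoxymethyl)-3-methylhepta-3,4,6-triene-1,2-diol | OC[C@H](O)C(C)=[C@]=C([H])C(=C)C(OCC)OCC | intermediate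
7 | (2R,aR)-6-(diethoxymethyl)-2-hydroxy-3-methylhepta-3,4,6-trien-1-yl 4-methylbenzenesulfonate | Cc1ccc(cc1)S(=O)(=O)OC[C@H](O)C(C)=[C@]=C([H])C(=C)C(OCC)OCC | intermediate
8 | (2-methylprop-2-en-1-yl)magnesium chloride | C=C(C)C[Mg]Cl | starting material
9 | (2R)-2-[(aR)-5-(diethoxymethyl)hexa-2,3,5-trien-2-yl]oxirane | C1O[C@@H]1C(C)=[C@]=C([H])C(=C)C(OCC)OCC | intermediate (not isolated)
10 | (5S,aR)-9-(diethoxymethyl)-2,6-dimethyldeca-1,6,7,9-tetraen-5-ol | C=C(C)CC[C@H](O)C(C)=[C@]=C([H])C(=C)C(OCC)OCC | intermediate
11 | (2S,4aS)-7-(diethoxymethyl)-1,4a-dimethyl-2,3,4,4a,5,6-hexahydronaphthalen-2-ol | O[C@H]1CC[C@]2(C)CCC(C(OCC)OCC)=CC2=C1C | intermediate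
12 | (2S,4aS,7R)-7-(diethoxymethyl)-1,4a-dimethyl-2,3,4,4a,5,6,7,8-octahydronaphthalen-2-ol | O[C@H]1CC[C@]2(C)CC[C@@H](C(OCC)OCC)CC2=C1C | intermediate
13 | (2R,4aS,7S)-7-hydroxy-4a,8-dimethyl-1,2,3,4,4a,5,6,7-octahydronaphthalene-2-carbaldehyde | O[C@H]1CC[C@]2(C)CC[C@@H](C=O)CC2=C1C | intermediate
14 | (2S,4aS,7R)-7-ethynyl-1,4a-dimethyl-2,3,4,4a,5,6,7,8-octahydronaphthalen-2-ol | O[C@H]1CC[C@]2(C)CC[C@@H](C#C)CC2=C1C | intermediate
15 | methyl 2-[(2R,4aS,7S)-7-hydroxy-4a,8-dimethyl-1,2,3,4,4a,5,6,7-octahydronaphthalen-2-yl]prop-2-enoate (methyl 3β-hydroxyeudesma-4,11(13)-dien-12-oate) | C=C(C(=O)OC)[C@@H]1CC[C@@]2(C)CC[C@H](O)C(C)=C2C1 | intermediate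
16 | (2Z)-2-methylbut-2-enoic acid (angelic acid) | C/C=C(/C)C(=O)O | starting material
17 | (2Z)-2-methylbut-2-enoic 2,4,6-trichlorobenzoic anhydride | C/C=C(/C)C(=O)OC(=O)c1c(Cl)cc(Cl)cc1Cl | intermediate (not isolated)
18 | (2S,4aS,7R)-7-(3-methoxy-3-oxoprop-1-en-2-yl)-1,4a-dimethyl-2,3,4,4a,5,6,7,8-octahydronaphthalen-2-yl (2Z)-2-methylbut-2-enoate (methyl 3β-angeloyloxyeudesma-4,11(13)-dien-12-oate) | C=C(C(=O)OC)[C@@H]1CC[C@@]2(C)CC[C@H](OC(=O)/C(C)=C\C)C(C)=C2C1 | intermediate
19 | methyl 2-[(2R,4aS,7S,8aS)-8a-hydroperoxy-4a-methyl-8-methylidene-7-{[(2Z)-2-methylbut-2-enoyl]oxy}decahydronaphthalen-2-yl]prop-2-enoate | C=C(C(=O)OC)[C@@H]1CC[C@@]2(C)CC[C@H](OC(=O)/C(C)=C\C)C(=C)[C@]2(OO)C1 | target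

Total step count: 11. Longest linear sequence: 11 steps (1 to 19).

Steps most likely to fail

Step 5. The cycloaddition may be slower than thermal decay of the vinylallene (dimerisation, allene–alkene [2+2], polymerisation), because the dienophile is an unactivated 1,1-disubstituted alkene. The fallback sets out again from 10 and replaces the pericyclic process by a metal-mediated stepwise [4+2]: oxidative cyclisation of diene and alkene on the metal to a metallacycle, then reductive elimination. It would use a cationic monovalent rhodium catalyst, [Rh(cod)2]BF4 with P[OCH(CF3)2]3, in CH2Cl2 or trifluoroethanol at 25–60 °C. The tether geometry that fixes C10 is unchanged and the route is rejoined at 11. This fallback makes no new compound (F0).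

Step 6. Diimide may reduce the trisubstituted C6=C7 bond too slowly, may not distinguish it cleanly from C4=C5, or may add in part from the β-face. The fallback sets out from 11. The allylic acetal is hydrolysed (PPTS, wet acetone, rt) to the conjugated dienal (4aS,7S)-7-hydroxy-4a,8-dimethyl-3,4,4a,5,6,7-hexahydronaphthalene-2-carbaldehyde F1. This is then submitted to 1,4-reduction with [(Ph3P)CuH]6 in wet benzene/THF. Hydride should go to C6, the β-position, because the δ-carbon C4 is fully substituted. The resulting enolate is protonated and equilibrated at C7 (K2CO3, MeOH) towards the equatorial aldehyde, and the route is rejoined at 13. In this variant C7 is under thermodynamic rather than kinetic control, so a lower epimer ratio would be expected.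

Step 11. Singlet oxygen may attack the β-face or abstract the axial H6, which would give the C5 epimer or the 4-hydroperoxy-5-ene. The fallback sets out from 18 and has three stages:
- Epoxidation with mCPBA on the α-face, anti to the C10 methyl, gives methyl 3β-angeloyloxy-4α,5α-epoxyeudesm-11(13)-en-12-oate F2.
- Base-promoted epoxide-to-allylic-alcohol isomerisation with diethylaluminium 2,2,6,6-tetramethylpiperidide, Et2Al(NC9H18), removes a C15 hydrogen and opens the C4–O bond to give methyl 3β-angeloyloxy-5α-hydroxyeudesma-4(15),11(13)-dien-12-oate F3.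
- Acid-catalysed perhydrolysis (ethereal H2O2, TsOH cat., 0 °C) exchanges the tertiary allylic hydroxyl for hydroperoxyl through the allyl cation, which should be trapped at its tertiary terminus C5 anti to the C10 methyl, arriving at 19.

Further compounds
F0 | step 5 | none | none
F1 | step 6 | (4aS,7S)-7-hydroxy-4a,8-dimethyl-3,4,4a,5,6,7-hexahydronaphthalene-2-carbaldehyde | O[C@H]1CC[C@]2(C)CCC(C=O)=CC2=C1C
F2 | step 11 | methyl 3β-angeloyloxy-4α,5α-epoxyeudesm-11(13)-en-12-oate | C=C(C(=O)OC)[C@@H]1CC[C@@]2(C)CC[C@H](OC(=O)/C(C)=C\C)[C@@]3(C)O[C@@]23C1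
F3 | step 11 | methyl 3β-angeloyloxy-5α-hydroxyeudesma-4(15),11(13)-dien-12-oate | C=C(C(=O)OC)[C@@H]1CC[C@@]2(C)CC[C@H](OC(=O)/C(C)=C\C)C(=C)[C@]2(O)C1
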